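**Atom numbering used throughout.** Ring B (lactone): C1 (carbonyl), O2, C3, C4, C4a, C8a. Ring A (arene): C4a, C5, C6, C7, C8, C8a. The succinate carbons are C1' (bonded to C4) and C2'.

## Analysis of the target

Target 22 is a 3,4-dihydro-1H-isochromen-1-one: a six-membered lactone (ring B) fused to a pyrogallol ring A that carries hydroxyls on C5, C6 and C7 and hydrogen on C8. C3 bears a carboxyl group and C4 a succinic acid unit attached through C1', so four carboxyl carbons surround one secondary alcohol oxygen (O2), and only the aromatic one is esterified. The three stereocentres are contiguous, C3 (S), C4 (S) and C1' (R), with the C3 carboxyl and the C4 side chain trans on ring B. C3 and C1' are α to carbonyl groups and can epimerise with base, C4 is benzylic, and the pyrogallol is oxidised quickly by air in base. O2 can also lactonise onto the C1' carboxyl (five-membered ring) or the C2' carboxyl, and the C5 hydroxyl can reach the C3 and C1' carboxyls. The difficulty is therefore twofold: an acyclic stereotriad carrying four carboxyl groups must be built with control, and rings A and B must be formed in an order that leaves the right lactone. The strategy rests on the substitution pattern of ring A: carbon (C4) on C4a, oxygen on C5, C6 and C7, hydrogen on C8 and the carbonyl carbon on C8a. That is the imprint of a 3,4-dioxygenated furan added across a 2-ynoate that is substituted at its carbon 4, after the oxygen bridge has opened towards the alkyl-bearing side; C4a and C8a are the two alkyne carbons and C1 is the ynoate carbonyl.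

## Retrosynthetic reasoning

**22 back to 19.** The two phenols on C6 and C7 are traced to methyl ethers (21). The C1–O2 bond of ring B is then cut, which leads to 19, where O2 is still acylated by the C1' carbonyl as a γ-lactone and the aromatic carboxyl is a methyl ester. Ring B is thus made last, from groups already present: hydrolysis frees all four carboxylates (20), and on acidification O2 has to close onto C1.

**19 to 16 and 17 (key disconnection).** The C4a–C5 and C8a–C8 bonds are cut and the C5 oxygen is reconnected to C8 as a bridge. This splits ring A into a symmetrical four-carbon unit that brings both methoxy groups and the future C5 oxygen (17) and a two-carbon alkyne that is already part of the chain (16). Any other cut of ring A would leave the C4–C4a bond to be made at a crowded benzylic stereocentre. The gain is that the whole stereotriad can be assembled on a small aliphatic alkyne, where a ring can be used for stereocontrol. The forward reaction must add the furan to a singly activated alkyne, open the bridge of 18 in the right direction, and leave C4 untouched.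

**16 to 15, 13 and 12.** The C8a–C1 bond is cut, so the ynoate comes from the terminal alkyne 15 by carbonylation. This is placed last before the key step because a 2-ynoate with a hydrogen on C4 does not tolerate base. The C3 ester of 15 comes from the hydroxymethyl group of 13 by oxidation, and 13 from 12 by removal of both silyl groups.

**12 to 10 and 11.** The C1'–C2' bond is cut. In lactone 10 the alkyne on C4 and the silyloxymethyl group on C3 lie on the same face of a five-membered ring, so alkylation of its enolate with 11 from the open face sets C1' trans to both. This is the reason O2 and the C1' carbonyl are kept as a lactone all the way to 19 instead of as a silyl ether beside an ester; an open-chain enolate would give no such control.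

**10 to 9, 7 and 6.** The lactone C–O bond is traced to the acetonide oxygen on C3 of 7 (through diol 8), and 7 to malonate 6 by loss of one ester group.

**6 to 3 and 4, and 3 to 1 and 2.** The bond between C4 and the alkyne is cut: the magnesium acetylide 5 made from 4 adds in a conjugate sense to the alkylidene malonate 3. A doubly activated acceptor is chosen because alkynyl metals do not add to simple enoates. C4 is set relative to C3, and C3 comes from the chiral pool aldehyde 1, joined to 2 by a Knoevenagel condensation.

## Alternatives that were turned down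

**Alternative 1:** The C3–C4 and C1'–C2' bonds are cut together in a retro-[4+2] step, after the C3 carboxyl carbon and the C2' carboxyl carbon have been joined as the double bond of a cyclohexene; the ester linkage of ring B is the tether. In the forward direction the triene A1, a benzoate with an (E)-buta-1,3-dienyl group on the ester oxygen and a (Z)-acrylate arm in the ortho position, would cyclise thermally to the trans-fused tricycle A2. Cleavage of the cyclohexene double bond of A2 would then give both missing carboxyl groups.
- For it: ring A is bought complete, and ring B and the relative configuration of all three stereocentres come from one pericyclic step. The lactone cannot close the wrong way, because its C–O bond exists before any aliphatic carboxyl does. On this point it is stronger than the chosen route.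
- Against it: A1 has no stereocentre, so the single enantiomer would depend entirely on an external chiral catalyst for an ester-tethered cycloaddition. Such a tether prefers the unreactive ester conformation and needs high temperatures, at which the dienyl ester and the (Z)-acrylate are fragile. The trans ring fusion is also the harder outcome for a short tether.
- Comparison: it is shorter, but the absolute configuration is unsolved. The chosen route takes C3 from 1 and sets C4 and C1' under substrate control, and pays with a longer sequence and a lactone-selectivity question at the end.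

**Alternative 2:** Both carboxyl carbons of the succinate arm are removed (C1'–carboxyl and C2'–carboxyl), which leaves a vinyl group on C4 of a closed isochromanone, A3. In the forward direction a divalent palladium catalyst with a reoxidant would effect an oxidative double methoxycarbonylation of the vinyl group and give A4.
- For it: ring B and the C3 and C4 centres are already in place, and two C–C bonds plus C1' are made in one step. Its end game is shorter than that of the chosen route.
- Against it: C1' is created in the carbopalladation step with only the neighbouring C4 centre, or a ligand, to direct it. The C4 hydrogen is both allylic and benzylic, so β-hydride elimination and migration of the double bond into conjugation with ring A threaten C4. Monocarbonylation competes. A3 itself still needs an enantioselective synthesis with the trans 3,4 relationship.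
- Comparison: the chosen route sets C1' by alkylation of a rigid lactone (10 to 12), where the facial bias is predictable, and never passes through an organopalladium species next to C4.

**Alternative 3:** The C8a–C1 and C1–O2 bonds are cut, so the lactone carbonyl is removed as a one-carbon unit and the open-chain hydroxy triester A5 with a 2,3,4-trimethoxyphenyl group on C4 remains. In the forward direction the C3 hydroxyl would bind divalent palladium, palladation would occur at the only free ortho position (C8a), and insertion of the one-carbon unit with C–O bond formation would give A6.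
- For it: ring A is bought, there is only one ortho C–H bond, and the tert-butyl esters block the competing lactones, so the closure of ring B is unambiguous. Here it is stronger than the chosen route. A5 also needs a conjugate arylation, which is easier than a conjugate alkynylation.
- Against it: the directing group is a secondary alcohol α to an ester. It is a weak donor, and its palladium alkoxide has a β-hydrogen and can collapse to the α-keto ester. The electron-rich arene is exposed to a stoichiometric oxidant, and the C–H bond is flanked by the branched C4.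
- Comparison: the length is similar. Its risk sits in a C–H activation on a substrate class where alcohol oxidation is an open pathway. The key step of the chosen route is a cycloaddition and an ionisation with clear electronic guidance, and it delivers the C5 oxygen and the C1 carbon in the same operation.

Key step: step 10

Remark on the chemistry: O2 and the C1' carboxyl are masked together as a γ-lactone rather than as a silyl ether beside a methyl ester. The key-step precursor 16 and product 19 therefore carry this lactone; it fixes C1' in step 6 and is opened in step 11.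

## Route

Step 1
Reactants: 1 (4R)-2,2-dimethyl-1,3-dioxolane-4-carbaldehyde; 2 dimethyl propanedioate
Product: 3 dimethyl 2-{[(4S)-2,2-dimethyl-1,3-dioxolan-4-yl]methylidene}propanedioate
Conditions: piperidine (0.1 equiv), AcOH (0.1 equiv), 4 Å MS, toluene, 0 °C → rt
Reagents that add atoms: none
Why: Knoevenagel condensation of an aldehyde with an active methylene compound; the mild amine/acid pair at or below room temperature is chosen so that the α-alkoxy aldehyde should not racemise, and the C3 centre is carried over unchanged (its descriptor becomes S only because the priorities change).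

Step 2
Reactants: 3 dimethyl 2-{[(4S)-2,2-dimethyl-1,3-dioxolan-4-yl]methylidene}propanedioate; 4 ethynyltri(propan-2-yl)silane
Product: 6 dimethyl 2-{(1S)-1-[(4S)-2,2-dimethyl-1,3-dioxolan-4-yl]-3-[tri(propan-2-yl)silyl]prop-2-yn-1-yl}propanedioate, via alkynylmagnesium bromide 5 (not isolated)
Conditions: 4, EtMgBr, THF, 0 °C → rt; then 3, THF, −40 → 0 °C; aq. NH4Cl
Reagents that add atoms: none
Why: Conjugate (Michael) addition of an alkynyl Grignard reagent to an alkylidene malonate, a doubly activated acceptor that accepts alkynyl metals where simple enoates do not. The ester cis to C3 holds the C3–H in the alkene plane (allylic 1,3-strain), so the two faces of C4 are flanked by the ring oxygen and by the ring CH2. Attack anti to the C–C bond, on the face where magnesium can bind the dioxolane oxygen, should give the (1S) centre at C4 (syn adduct).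

Step 3
Reactants: 6 dimethyl 2-{(1S)-1-[(4S)-2,2-dimethyl-1,3-dioxolan-4-yl]-3-[tri(propan-2-yl)silyl]prop-2-yn-1-yl}propanedioate
Product: 7 methyl (3S)-3-[(4S)-2,2-dimethyl-1,3-dioxolan-4-yl]-5-[tri(propan-2-yl)silyl]pent-4-ynoate
Conditions: LiCl, H2O, DMSO, 130 °C
Reagents that add atoms: none
Why: Krapcho dealkoxycarbonylation of a monosubstituted malonate under near-neutral conditions; the acetonide and the hindered silylalkyne should survive, and C4 has no acidic hydrogen.

Step 4
Reactants: 7 methyl (3S)-3-[(4S)-2,2-dimethyl-1,3-dioxolan-4-yl]-5-[tri(propan-2-yl)silyl]pent-4-ynoate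
Product: 9 (4S,5S)-5-(hydroxymethyl)-4-{[tri(propan-2-yl)silyl]ethynyl}oxolan-2-one, via dihydroxy ester 8 (not isolated)
Conditions: TsOH·H2O (0.2 equiv), MeOH/H2O (9:1), 50 °C; then toluene, 60 °C
Reagents that add atoms: none
Why: Acid-catalysed acetal hydrolysis followed by lactonisation of the γ-hydroxy ester; the five-membered lactone from the secondary C3 hydroxyl should be favoured over the six-membered one from the primary hydroxyl. No stereocentre is touched, so the alkyne and the hydroxymethyl group end up cis on the ring.

Step 5
Reactants: 9 (4S,5S)-5-(hydroxymethyl)-4-{[tri(propan-2-yl)silyl]ethynyl}oxolan-2-one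
Product: 10 (4S,5S)-5-({[tert-butyl(dimethyl)silyl]oxy}methyl)-4-{[tri(propan-2-yl)silyl]ethynyl}oxolan-2-one
Conditions: TBSCl, imidazole, DMF, 0 °C → rt
Reagents that add atoms: tert-butyl(chloro)dimethylsilane, CC(C)(C)[Si](C)(C)Cl
Why: Standard silylation of a primary alcohol; it removes the only O–H before the enolate step.

Step 6
Reactants: 10 (4S,5S)-5-({[tert-butyl(dimethyl)silyl]oxy}methyl)-4-{[tri(propan-2-yl)silyl]ethynyl}oxolan-2-one; 11 methyl bromoacetate
Product: 12 methyl 2-[(3R,4S,5S)-5-({[tert-butyl(dimethyl)silyl]oxy}methyl)-2-oxo-4-{[tri(propan-2-yl)silyl]ethynyl}oxolan-3-yl]acetate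
Conditions: LiN(SiMe3)2, THF, −78 °C; then 11, −78 → −40 °C
Reagents that add atoms: none
Why: Alkylation of a γ-butyrolactone lithium enolate; the alkyne on C4 and the silyloxymethyl group on C3 shield the same face, so the electrophile should enter from the other face and place the new C1' centre (3R in 12) trans to both.

Step 7
Reactants: 12 methyl 2-[(3R,4S,5S)-5-({[tert-butyl(dimethyl)silyl]oxy}methyl)-2-oxo-4-{[tri(propan-2-yl)silyl]ethynyl}oxolan-3-yl]acetate
Product: 13 methyl 2-[(3R,4S,5S)-4-ethynyl-5-(hydroxymethyl)-2-oxooxolan-3-yl]acetate
Conditions: Bu4NF, AcOH, THF, 0 °C → rt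
Reagents that add atoms: none
Why: Fluoride-mediated desilylation cleaves the O–Si bond and the alkynyl C–Si bond in one operation; buffering with acetic acid should keep the alkoxide from attacking the lactone or the ester.

Step 8
Reactants: 13 methyl 2-[(3R,4S,5S)-4-ethynyl-5-(hydroxymethyl)-2-oxooxolan-3-yl]acetate
Product: 15 methyl (2S,3S,4R)-3-ethynyl-4-(2-methoxy-2-oxoethyl)-5-oxooxolane-2-carboxylate, via carboxylic acid 14 (not isolated)
Conditions: TEMPO (0.2 equiv), PhI(OAc)2, MeCN/H2O, rt; crude acid, then Me3SiCHN2, toluene/MeOH, 0 °C
Reagents that add atoms: water, O; (trimethylsilyl)diazomethane, C[Si](C)(C)C=[N+]=[N-]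
Why: Nitroxyl-catalysed oxidation of a primary alcohol to the acid through the aldehyde hydrate, under slightly acidic conditions that should not epimerise C3, followed by methylation with a diazoalkane, which does not add to an unactivated terminal alkyne. The ester is needed because a free 4-alkynoic acid would cyclise onto the alkyne under divalent palladium in step 9.

Step 9
Reactants: 15 methyl (2S,3S,4R)-3-ethynyl-4-(2-methoxy-2-oxoethyl)-5-oxooxolane-2-carboxylate
Product: 16 methyl (2S,3S,4R)-4-(2-methoxy-2-oxoethyl)-3-(3-methoxy-3-oxoprop-1-yn-1-yl)-5-oxooxolane-2-carboxylate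
Conditions: PdCl2 (5 mol %), CuCl2 (2.2 equiv), NaOAc (2.2 equiv), CO (1 atm), MeOH, rt
Reagents that add atoms: carbon monoxide, [C-]#[O+]; methanol, CO
Why: Oxidative alkoxycarbonylation of a terminal alkyne: divalent palladium forms the alkynyl complex, carbon monoxide and methanol supply the methoxycarbonyl ligand, reductive elimination gives the 2-ynoate and CuCl2 reoxidises palladium. No strong base is present, so the hydrogens on C1', C3 and C4 should not be at risk.

Step 10
Reactants: 16 methyl (2S,3S,4R)-4-(2-methoxy-2-oxoethyl)-3-(3-methoxy-3-oxoprop-1-yn-1-yl)-5-oxooxolane-2-carboxylate; 17 3,4-dimethoxyfuran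
Product: 19 methyl (2S,3S,4R)-3-[2-hydroxy-3,4-dimethoxy-6-(methoxycarbonyl)phenyl]-4-(2-methoxy-2-oxoethyl)-5-oxooxolane-2-carboxylate, via oxanorbornadiene 18 (not isolated)
Conditions: 17 (3 equiv), toluene, 90 °C, sealed tube; concentrate; then CF3CO2H (1 equiv), CH2Cl2, 0 °C
Reagents that add atoms: none
Why: Furan 17, made electron-rich by its two methoxy groups, adds as the diene across the triple bond of 16 in a thermal suprafacial [4+2] cycloaddition that forms C4a–C5 and C8a–C8 together and closes the six-membered carbocycle of 18; this is the known furan–alkynoate Diels–Alder reaction, so ring A is closed by cycloaddition and not by a cyclisation of a chain. The two bridgehead centres of 18 form as a mixture, which is of no consequence because both become sp2 carbons. Acid then ionises the bridge C–O bond at C8, the bridgehead next to the ester-bearing carbon: the cation formed is an allyl cation with the ester on its central carbon and is also an oxocarbenium ion through the C6 methoxy group, whereas ionisation at C5 would place positive charge on the ester-bearing carbon. Loss of the C5 proton aromatises ring A and leaves the former bridge oxygen as the C5 hydroxyl, which is the known acid-mediated isomerisation of 7-oxanorbornadienes to phenols. Because 17 is symmetrical the cycloaddition has no regiochemical question, and the only selectivity required is the direction of bridge opening, which the position of the ester should secure. No lasting stereocentre is created; the step must preserve C4, which is propargylic in 16 and lies next to a cationic ring carbon during the opening. The absence of base and the lactone ring, which disfavours an exocyclic double bond at C4, should protect it.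

Step 11
Reactants: 19 methyl (2S,3S,4R)-3-[2-hydroxy-3,4-dimethoxy-6-(methoxycarbonyl)phenyl]-4-(2-methoxy-2-oxoethyl)-5-oxooxolane-2-carboxylate
Product: 21 (2R)-2-[(3S,4S)-3-carboxy-5-hydroxy-6,7-dimethoxy-1-oxo-3,4-dihydro-1H-isochromen-4-yl]butanedioic acid, via hydroxy tetraacid 20 (not isolated)
Conditions: LiOH, THF/H2O (degassed), 0 → 40 °C; then aq. HCl to pH 1, rt → 40 °C
Reagents that add atoms: lithium hydroxide, [Li+].[OH-]
Why: Saponification of the three methyl esters and the γ-lactone, then acid-catalysed lactonisation of the C3 hydroxyl. Closure onto the ortho aryl carboxyl gives the benzo-fused six-membered lactone with the C3 carboxyl and the C4 branch trans, which should be preferred over the γ-lactone that forces the doubly ortho-substituted aryl group cis to the C3 carboxyl. Carboxylates are not enolised by hydroxide, so C3 and C1' should hold once the esters are cleaved.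

Step 12
Reactants: 21 (2R)-2-[(3S,4S)-3-carboxy-5-hydroxy-6,7-dimethoxy-1-oxo-3,4-dihydro-1H-isochromen-4-yl]butanedioic acid
Product: 22 (2R)-2-[(3S,4S)-3-carboxy-5,6,7-trihydroxy-1-oxo-3,4-dihydro-1H-isochromen-4-yl]butanedioic acid
Conditions: BBr3 (excess), CH2Cl2, −78 °C → rt; then H2O, 0 °C
Reagents that add atoms: none
Why: Lewis-acid cleavage of the two aryl methyl ethers (boron binds the ether oxygen and bromide attacks the methyl group); the medium is acidic throughout, so the pyrogallol is not exposed to base and air, and the lactone and the three stereocentres should not be affected.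

## Compound list

1 | (4R)-2,2-dimethyl-1,3-dioxolane-4-carbaldehyde, (R)-glyceraldehyde acetonide | CC1(C)OC[C@H](C=O)O1 | starting material
2 | dimethyl propanedioate (dimethyl malonate) | COC(=O)CC(=O)OC | starting material
3 | dimethyl 2-{[(4S)-2,2-dimethyl-1,3-dioxolan-4-yl]methylidene}propanedioate | COC(=O)C(C(=O)OC)=C[C@H]1COC(C)(C)O1 | intermediate
4 | ethynyltri(propan-2-yl)silane | C#C[Si](C(C)C)(C(C)C)C(C)C | starting material
5 | bromo{[tri(propan-2-yl)silyl]ethynyl}magnesium | Br[Mg]C#C[Si](C(C)C)(C(C)C)C(C)C | intermediate
6 | dimethyl 2-{(1S)-1-[(4S)-2,2-dimethyl-1,3-dioxolan-4-yl]-3-[tri(propan-2-yl)silyl]prop-2-yn-1-yl}propanedioate | COC(=O)C(C(=O)OC)[C@@H](C#C[Si](C(C)C)(C(C)C)C(C)C)[C@H]1COC(C)(C)O1 | intermediate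
7 | methyl (3S)-3-[(4S)-2,2-dimethyl-1,3-dioxolan-4-yl]-5-[tri(propan-2-yl)silyl]pent-4-ynoate | COC(=O)C[C@@H](C#C[Si](C(C)C)(C(C)C)C(C)C)[C@H]1COC(C)(C)O1 | intermediate
8 | methyl (3S,4S)-4,5-dihydroxy-3-{[tri(propan-2-yl)silyl]ethynyl}pentanoate | COC(=O)C[C@@H](C#C[Si](C(C)C)(C(C)C)C(C)C)[C@H](O)CO | intermediate
9 | (4S,5S)-5-(hydroxymethyl)-4-{[tri(propan-2-yl)silyl]ethynyl}oxolan-2-one | O=C1C[C@@H](C#C[Si](C(C)C)(C(C)C)C(C)C)[C@@H](CO)O1 | intermediate
10 | (4S,5S)-5-({[tert-butyl(dimethyl)silyl]oxy}methyl)-4-{[tri(propan-2-yl)silyl]ethynyl}oxolan-2-one | O=C1C[C@@H](C#C[Si](C(C)C)(C(C)C)C(C)C)[C@@H](CO[Si](C)(C)C(C)(C)C)O1 | intermediate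
11 | methyl bromoacetate | COC(=O)CBr | starting material
12 | methyl 2-[(3R,4S,5S)-5-({[tert-butyl(dimethyl)silyl]oxy}methyl)-2-oxo-4-{[tri(propan-2-yl)silyl]ethynyl}oxolan-3-yl]acetate | COC(=O)C[C@@H]1[C@@H](C#C[Si](C(C)C)(C(C)C)C(C)C)[C@@H](CO[Si](C)(C)C(C)(C)C)OC1=O | intermediate
13 | methyl 2-[(3R,4S,5S)-4-ethynyl-5-(hydroxymethyl)-2-oxooxolan-3-yl]acetate | COC(=O)C[C@@H]1[C@@H](C#C)[C@@H](CO)OC1=O | intermediate
14 | (2S,3S,4R)-3-ethynyl-4-(2-methoxy-2-oxoethyl)-5-oxooxolane-2-carboxylic acid | COC(=O)C[C@@H]1[C@@H](C#C)[C@@H](C(=O)O)OC1=O | intermediate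
15 | methyl (2S,3S,4R)-3-ethynyl-4-(2-methoxy-2-oxoethyl)-5-oxooxolane-2-carboxylate | COC(=O)C[C@@H]1[C@@H](C#C)[C@@H](C(=O)OC)OC1=O | intermediate
16 | methyl (2S,3S,4R)-4-(2-methoxy-2-oxoethyl)-3-(3-methoxy-3-oxoprop-1-yn-1-yl)-5-oxooxolane-2-carboxylate | COC(=O)C[C@@H]1[C@@H](C#CC(=O)OC)[C@@H](C(=O)OC)OC1=O | intermediate
17 | 3,4-dimethoxyfuran | COc1cocc1OC | starting material
18 | methyl 5,6-dimethoxy-3-[(2S,3S,4R)-2-(methoxycarbonyl)-4-(2-methoxy-2-oxoethyl)-5-oxooxolan-3-yl]-7-oxabicyclo[2.2.1]hepta-2,5-diene-2-carboxylate (both bridgehead diastereomers) | COC(=O)C[C@@H]1[C@@H](C2=C(C(=O)OC)C3OC2C(OC)=C3OC)[C@@H](C(=O)OC)OC1=O | intermediate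
19 | methyl (2S,3S,4R)-3-[2-hydroxy-3,4-dimethoxy-6-(methoxycarbonyl)phenyl]-4-(2-methoxy-2-oxoethyl)-5-oxooxolane-2-carboxylate | COC(=O)C[C@@H]1[C@@H](c2c(O)c(OC)c(OC)cc2C(=O)OC)[C@@H](C(=O)OC)OC1=O | intermediate
20 | (2R,3S,4S)-3-(2-carboxy-6-hydroxy-4,5-dimethoxyphenyl)-4-hydroxybutane-1,2,4-tricarboxylic acid | O=C(O)C[C@@H](C(=O)O)[C@@H](c1c(O)c(OC)c(OC)cc1C(=O)O)[C@H](O)C(=O)O | intermediate
21 | (2R)-2-[(3S,4S)-3-carboxy-5-hydroxy-6,7-dimethoxy-1-oxo-3,4-dihydro-1H-isochromen-4-yl]butanedioic acid | O=C(O)C[C@@H](C(=O)O)[C@H]1c2c(cc(OC)c(OC)c2O)C(=O)O[C@@H]1C(=O)O | intermediate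
22 | (2R)-2-[(3S,4S)-3-carboxy-5,6,7-trihydroxy-1-oxo-3,4-dihydro-1H-isochromen-4-yl]butanedioic acid | O=C(O)C[C@@H](C(=O)O)[C@H]1c2c(cc(O)c(O)c2O)C(=O)O[C@@H]1C(=O)O | target

## Step count and least certain steps

Total step count: 12. Longest linear sequence: 12 steps (1 to 22).

**Step 10 (key step).** The most likely failure is a cycloaddition that is too slow: only one ester activates the alkyne and its other carbon carries a branched ring carbon, so thermal or acid-induced decomposition of the electron-rich furan may outrun it. The second concern is erosion of C4 by loss of the C4 proton from the cationic intermediate during bridge opening. Fallback: covalent activation of the dienophile in place of higher temperature. It sets out from 15 and returns at 21. The oxidative carbonylation of step 9 would be run in 2,2,2-trifluoroethanol to give methyl (2S,3S,4R)-4-(2-methoxy-2-oxoethyl)-5-oxo-3-[3-oxo-3-(2,2,2-trifluoroethoxy)prop-1-yn-1-yl]oxolane-2-carboxylate F1, whose more electron-poor ester should lower the barrier to addition of 17. The cycloadduct, methyl 2,2,2-trifluoroethyl-ester analogue of the bridged diene F2, would be opened with acid as before to the aryl 2,2,2-trifluoroethyl ester F3. The hydrolysis of step 11 cleaves this ester together with the others, so F3 would give 21 through 20.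

**Step 2.** The most likely failure is poor facial selectivity, because attack anti to the C–O bond of the dioxolane competes with the chelation-assisted attack on the oxygen-bearing face; γ-deprotonation with opening of the dioxolane is a second possibility. Fallback: reagent control in place of substrate control. It sets out from 1 and returns at 9. Knoevenagel condensation of 1 with 2,2-dimethyl-1,3-dioxane-4,6-dione would give 5-{[(4S)-2,2-dimethyl-1,3-dioxolan-4-yl]methylidene}-2,2-dimethyl-1,3-dioxane-4,6-dione F4. Conjugate addition of 4 under catalysis by [RhCl(C2H4)2]2 (monovalent rhodium) with an enantiopure bisphosphine, the ligand antipode chosen to reinforce attack on the required face, would give 5-{(1S)-1-[(4S)-2,2-dimethyl-1,3-dioxolan-4-yl]-3-[tri(propan-2-yl)silyl]prop-2-yn-1-yl}-2,2-dimethyl-1,3-dioxane-4,6-dione F5. Aqueous acid with heating would remove both acetonides, the C3 hydroxyl would open the dioxanedione to (4S,5S)-5-(hydroxymethyl)-2-oxo-4-{[tri(propan-2-yl)silyl]ethynyl}oxolane-3-carboxylic acid F6, and F6 would lose carbon dioxide to give 9.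

**Step 9.** The most likely failures are over-carbonylation to a maleate-type diester, chloropalladation of the alkyne, and copper-mediated oxidative dimerisation of the alkyne. Fallback: carboxylation with carbon dioxide in place of carbon monoxide. It sets out from 15 and returns at 16. With AgI (catalytic) and Cs2CO3 under CO2 (1 atm) in DMF at room temperature, the silver acetylide would be carboxylated to 3-[(2S,3S,4R)-2-(methoxycarbonyl)-4-(2-methoxy-2-oxoethyl)-5-oxooxolan-3-yl]prop-2-ynoic acid F7, formed as its caesium salt and methylated in the same flask with MeI to give 16. The price is a carbonate base, which puts the C3 hydrogen at some risk; the lactone α-centre is already in its more stable trans arrangement.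

**Step 11.** The most likely failure is lactonisation onto the wrong carboxyl after acidification (back onto C1' as the five-membered lactone, onto C2', or dihydrocoumarin formation by the C5 hydroxyl), giving isomeric lactone acids; partial epimerisation at C1' or C3 during the basic phase is the second concern. Fallback: acyl transfer at the ester stage followed by non-hydrolytic deprotection. It sets out from 19 and returns at 22. Catalytic NaOMe in MeOH at 0 °C would open the γ-lactone to the methyl ester and let the C3 alkoxide close onto the neighbouring aryl ester, giving dimethyl (2R)-2-[(3S,4S)-5-hydroxy-6,7-dimethoxy-3-(methoxycarbonyl)-1-oxo-3,4-dihydro-1H-isochromen-4-yl]butanedioate F8, which would be separated from unchanged 19 (recycled). Excess BBr3 in CH2Cl2 would then cleave both methyl ethers and the three methyl esters without opening ring B by hydrolysis, and aqueous work-up would give 22.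

## Further compounds

F1 | step 10 | methyl (2S,3S,4R)-4-(2-methoxy-2-oxoethyl)-5-oxo-3-[3-oxo-3-(2,2,2-trifluoroethoxy)prop-1-yn-1-yl]oxolane-2-carboxylate | COC(=O)C[C@@H]1[C@@H](C#CC(=O)OCC(F)(F)F)[C@@H](C(=O)OC)OC1=O
F2 | step 10 | 2,2,2-trifluoroethyl 5,6-dimethoxy-3-[(2S,3S,4R)-2-(methoxycarbonyl)-4-(2-methoxy-2-oxoethyl)-5-oxooxolan-3-yl]-7-oxabicyclo[2.2.1]hepta-2,5-diene-2-carboxylate | COC(=O)C[C@@H]1[C@@H](C2=C(C(=O)OCC(F)(F)F)C3OC2C(OC)=C3OC)[C@@H](C(=O)OC)OC1=O
F3 | step 10 | methyl (2S,3S,4R)-3-{2-hydroxy-3,4-dimethoxy-6-[(2,2,2-trifluoroethoxy)carbonyl]phenyl}-4-(2-methoxy-2-oxoethyl)-5-oxooxolane-2-carboxylate | COC(=O)C[C@@H]1[C@@H](c2c(O)c(OC)c(OC)cc2C(=O)OCC(F)(F)F)[C@@H](C(=O)OC)OC1=O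
F4 | step 2 | 5-{[(4S)-2,2-dimethyl-1,3-dioxolan-4-yl]methylidene}-2,2-dimethyl-1,3-dioxane-4,6-dione | CC1(C)OC[C@H](C=C2C(=O)OC(C)(C)OC2=O)O1
F5 | step 2 | 5-{(1S)-1-[(4S)-2,2-dimethyl-1,3-dioxolan-4-yl]-3-[tri(propan-2-yl)silyl]prop-2-yn-1-yl}-2,2-dimethyl-1,3-dioxane-4,6-dione | CC1(C)OC[C@H]([C@H](C#C[Si](C(C)C)(C(C)C)C(C)C)C2C(=O)OC(C)(C)OC2=O)O1
F6 | step 2 | (4S,5S)-5-(hydroxymethyl)-2-oxo-4-{[tri(propan-2-yl)silyl]ethynyl}oxolane-3-carboxylic acid | OC(=O)C1[C@@H](C#C[Si](C(C)C)(C(C)C)C(C)C)[C@@H](CO)OC1=O
F7 | step 9 | 3-[(2S,3S,4R)-2-(methoxycarbonyl)-4-(2-methoxy-2-oxoethyl)-5-oxooxolan-3-yl]prop-2-ynoic acid | COC(=O)C[C@@H]1[C@@H](C#CC(=O)O)[C@@H](C(=O)OC)OC1=O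
F8 | step 11 | dimethyl (2R)-2-[(3S,4S)-5-hydroxy-6,7-dimethoxy-3-(methoxycarbonyl)-1-oxo-3,4-dihydro-1H-isochromen-4-yl]butanedioate | COC(=O)C[C@@H](C(=O)OC)[C@H]1c2c(cc(OC)c(OC)c2O)C(=O)O[C@@H]1C(=O)OC
A1 | alternative 1 | (1E)-buta-1,3-dien-1-yl 3,4,5-trimethoxy-2-[(1Z)-3-methoxy-3-oxoprop-1-en-1-yl]benzoate | C=C/C=C/OC(=O)c1cc(OC)c(OC)c(OC)c1/C=C\C(=O)OC
A2 | alternative 1 | methyl 8,9,10-trimethoxy-6-oxo-1,2,4a,10b-tetrahydro-6H-benzo[c]chromene-1-carboxylate, trans ring fusion, configuration as in the SMILES | C1=CC[C@@H](C(=O)OC)[C@H]2c3c(cc(OC)c(OC)c3OC)C(=O)O[C@@H]21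
A3 | alternative 2 | methyl (3S,4S)-4-ethenyl-5,6,7-trimethoxy-1-oxo-3,4-dihydro-1H-isochromene-3-carboxylate | C=C[C@H]1c2c(cc(OC)c(OC)c2OC)C(=O)O[C@@H]1C(=O)OC
A4 | alternative 2 | dimethyl (2R)-2-[(3S,4S)-5,6,7-trimethoxy-3-(methoxycarbonyl)-1-oxo-3,4-dihydro-1H-isochromen-4-yl]butanedioate | COC(=O)C[C@@H](C(=O)OC)[C@H]1c2c(cc(OC)c(OC)c2OC)C(=O)O[C@@H]1C(=O)OC
A5 | alternative 3 | tri-tert-butyl (2R,3S,4S)-4-hydroxy-3-(2,3,4-trimethoxyphenyl)butane-1,2,4-tricarboxylate | CC(C)(C)OC(=O)C[C@@H](C(=O)OC(C)(C)C)[C@@H](c1ccc(OC)c(OC)c1OC)[C@H](O)C(=O)OC(C)(C)C
A6 | alternative 3 | di-tert-butyl (2R)-2-[(3S,4S)-3-(tert-butoxycarbonyl)-5,6,7-trimethoxy-1-oxo-3,4-dihydro-1H-isochromen-4-yl]butanedioate | CC(C)(C)OC(=O)C[C@@H](C(=O)OC(C)(C)C)[C@H]1c2c(cc(OC)c(OC)c2OC)C(=O)O[C@@H]1C(=O)OC(C)(C)C
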